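**Retrosynthetic overview**

1. Locants: C1 = C(OH)(CH2OBz), C2 = CH(OAc), C3 = CH(OBz), C4=C5 = alkene, C6 = ring C=O, C7 = CH2OBz carbon. The last disconnection is the C4=C5 double bond, made by dehydrogenation of the saturated ketone 11.
2. Key disconnection: the C1–C2 bond of cyclohexanone 11, made by an acyloin (α-ketol) ring expansion of the 1-acylcyclopentanol 10, in which C2 shifts from C6 to C1. The enabling feature is the tertiary α-ketol C1(OH)–C6(=O) of the six-membered ring; its transposed form is a cyclopentanol (ring atoms C6, C2, C3, C4, C5) that carries C1 as an exocyclic ketone.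
3. 10 comes from the flat cyclopentenyl ketone 8 by one cis-dihydroxylation of C6=C2 anti to the C3 benzoate (sets C2 and the relay center C6), then acetylation of O2.
4. 8 comes from methyl 3-oxocyclopent-1-ene-1-carboxylate by CBS reduction (sets C3), benzoylation, and a diazoketone/benzoic acid sequence that installs C7–OBz.
5. Ring order: the five-membered carbocycle is purchased; the six-membered ring is formed once, in the key step; no other ring is made.

Key step: step 8

Remark: compound 1 is taken as a catalogue compound; Bz = benzoyl, Ac = acetyl; the locants C1–C7 above are used for all intermediates.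

**Route**

Step 1
Reactants: 1 methyl 3-oxocyclopent-1-ene-1-carboxylate
Product: 2 methyl (R)-3-hydroxycyclopent-1-ene-1-carboxylate
Conditions: (S)-1-methyl-3,3-diphenyltetrahydro-1H,3H-pyrrolo[1,2-c][1,3,2]oxazaborole ((S)-Me-CBS, 10 mol %), BH3·SMe2 (0.7 equiv), THF, −20 °C; then MeOH
Reagents that add atoms: none
Why: Corey–Bakshi–Shibata reduction, in which the oxazaborolidine–borane complex binds the ring ketone anti to the alkenyl arm (the larger group) and delivers hydride to one face, which for the (S)-catalyst should give the (R)-allylic alcohol (the future C3, the only stereocenter not set by relay), while the ester and the electron-poor alkene should stay untouched at low temperature.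

Step 2
Reactants: 2 methyl (R)-3-hydroxycyclopent-1-ene-1-carboxylate
Product: 3 (R)-3-hydroxycyclopent-1-ene-1-carboxylic acid
Conditions: LiOH·H2O (1.5 equiv), THF/H2O 3:1, 0 °C; then 1 M HCl to pH 3
Reagents that add atoms: lithium hydroxide, [Li+].[OH-]
Why: Saponification (acyl–oxygen cleavage) of the methyl enoate, in which the allylic carbinol center is not involved and mild acidification returns the free acid.

Step 3
Reactants: 3 (R)-3-hydroxycyclopent-1-ene-1-carboxylic acid
Product: 5 (R)-3-(benzoyloxy)cyclopent-1-ene-1-carboxylic acid, via mixed benzoic anhydride 4 (not isolated)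
Conditions: BzCl (2.3 equiv), pyridine, 4-(dimethylamino)pyridine (5 mol %), CH2Cl2, 0 °C to rt; then H2O/THF, rt
Reagents that add atoms: benzoyl chloride, O=C(Cl)c1ccccc1; water, O (may supply one carboxyl oxygen when 4 is hydrolysed)
Why: Pyridine-mediated O-benzoylation of the allylic alcohol with retention at the carbinol carbon, the carboxyl group being acylated as well to the mixed anhydride 4, which aqueous pyridine should hydrolyse back to the acid.

Step 4
Reactants: 5 (R)-3-(benzoyloxy)cyclopent-1-ene-1-carboxylic acid
Product: 7 (R)-3-(2-diazoacetyl)cyclopent-2-en-1-yl benzoate, via acid chloride 6 (not isolated)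
Conditions: (COCl)2 (1.3 equiv), DMF (cat.), CH2Cl2, 0 °C to rt, evaporate; then CH2N2 (2.5 equiv), Et2O, 0 °C
Reagents that add atoms: diazomethane, C=[N+]=[N-]
Why: Acid chloride formation followed by acylation of diazomethane (first stage of the Arndt–Eistert sequence), the second equivalent of diazomethane scavenging HCl so that the diazoketone and not the chloromethyl ketone forms, and acylation being far faster at 0 °C than dipolar cycloaddition to the trisubstituted alkene.

Step 5
Reactants: 7 (R)-3-(2-diazoacetyl)cyclopent-2-en-1-yl benzoate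
Product: 8 (R)-3-[2-(benzoyloxy)acetyl]cyclopent-2-en-1-yl benzoate
Conditions: PhCO2H (3 equiv), Rh2(OAc)4 (1 mol %), CH2Cl2, rt
Reagents that add atoms: benzoic acid, OC(=O)c1ccccc1
Why: Rhodium-carbenoid O–H insertion into a carboxylic acid, the standard conversion of a diazomethyl ketone into an α-acyloxy ketone, which installs C7–OBz next to the C1 ketone without touching the enone or the allylic benzoate.

Step 6
Reactants: 8 (R)-3-[2-(benzoyloxy)acetyl]cyclopent-2-en-1-yl benzoate
Product: 9 (1R,2S,3R)-3-[2-(benzoyloxy)acetyl]-2,3-dihydroxycyclopentyl benzoate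
Conditions: OsO4 (2 mol %), N-methylmorpholine N-oxide (1.3 equiv), citric acid (0.75 equiv), tBuOH/H2O 1:1, rt
Reagents that add atoms: osmium tetroxide, O=[Os](=O)(=O)=O (transfers both oxygens); N-methylmorpholine N-oxide, C[N+]1([O-])CCOCC1 (restores the oxidant); water, O (hydrolysis of the osmate ester)
Why: Catalytic OsO4 cis-dihydroxylation (citric acid-accelerated protocol for electron-poor alkenes) of the enone C6=C2, suprafacial and from the ring face opposite to the allylic C3 benzoate (steric approach control, in line with the empirical anti preference of allylic esters), so that C6–OH and C2–OH should be cis to each other and trans to C3–OBz.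

Step 7
Reactants: 9 (1R,2S,3R)-3-[2-(benzoyloxy)acetyl]-2,3-dihydroxycyclopentyl benzoate
Product: 10 (1R,2S,3R)-2-acetoxy-3-[2-(benzoyloxy)acetyl]-3-hydroxycyclopentyl benzoate
Conditions: Ac2O (1.3 equiv), pyridine, 4-(dimethylamino)pyridine (5 mol %), CH2Cl2, 0 °C
Reagents that add atoms: acetic anhydride, CC(=O)OC(C)=O
Why: Nucleophile-catalysed acylation, selective for the secondary C2 hydroxyl over the tertiary α-keto hydroxyl on C6 for steric reasons, the trans relationship on the five-membered ring preventing migration of the neighbouring benzoate.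

Step 8
Reactants: 10 (1R,2S,3R)-2-acetoxy-3-[2-(benzoyloxy)acetyl]-3-hydroxycyclopentyl benzoate
Product: 11 [(1S,2S,3R)-2-acetoxy-3-(benzoyloxy)-1-hydroxy-6-oxocyclohexyl]methyl benzoate
Conditions: Sc(OTf)3 (10 mol %), ClCH2CH2Cl, 60 °C
Reagents that add atoms: none
Why: Scandium triflate binds the tertiary C6 hydroxyl and the C1 ketone oxygen together, which holds the ketol cisoid and polarises the C1 carbonyl, and the ring bond C6–C2, lying nearly perpendicular to the carbonyl plane, shifts with its electron pair from C6 to C1 while the C6 oxygen becomes the ring ketone (acyloin or α-ketol rearrangement). The closest known reaction type is the Lewis-acid ring expansion of 1-acylcyclopentanols to 2-hydroxycyclohexanones, best documented as the D-homoannulation of 17-hydroxy-20-oxo-21-acyloxy steroids, which carry the same acyloxyacetyl carbinol. The six-membered ring (C1 to C6) is closed by this concerted suprafacial 1,2-shift, a one-carbon ring expansion in which the five-membered ring is opened in the same event, so no cyclisation of an open chain is involved. C2 migrates with retention and C3 is untouched; the new stereocenter C1 is controlled by the configuration at C6 of 10, because in the chelate C2 can reach only the carbonyl face on its own side, and this puts the new C1 hydroxyl cis to the C2 acetate. The step needs migration of C2 rather than of the ring methylene C5 (which would attack the other carbonyl face): C2 is the more substituted, oxygen-bearing terminus, and 11 is the only ketol isomer free of cyclopentane strain whose carbonyl carries a single α-oxygen, so rate and the reversible equilibrium should both favour it. It also needs the chelated pathway, since the transoid conformer used under basic conditions would give the C1 epimer, hence a chelating Lewis acid and no base.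

Step 9
Reactants: 11 [(1S,2S,3R)-2-acetoxy-3-(benzoyloxy)-1-hydroxy-6-oxocyclohexyl]methyl benzoate
Product: 12 2-O-acetylzeylenone = [(1S,5R,6S)-6-acetoxy-5-(benzoyloxy)-1-hydroxy-2-oxocyclohex-3-en-1-yl]methyl benzoate
Conditions: IBX (2-iodoxybenzoic acid, 2.5 equiv), DMSO/fluorobenzene 1:2, 70 °C
Reagents that add atoms: none
Why: IBX-mediated α,β-dehydrogenation of a ketone (enolisation, capture of the enol by the hypervalent iodine reagent, elimination), in which C1 is quaternary so that only the C5 methylene can enolise and only the C4=C5 enone can form, and no stereocenter carries an epimerisable hydrogen.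

**Compound list**

1 | methyl 3-oxocyclopent-1-ene-1-carboxylate | COC(=O)C1=CC(=O)CC1 | starting material
2 | methyl (R)-3-hydroxycyclopent-1-ene-1-carboxylate | COC(=O)C1=C[C@H](O)CC1 | intermediate
3 | (R)-3-hydroxycyclopent-1-ene-1-carboxylic acid | OC(=O)C1=C[C@H](O)CC1 | intermediate
4 | benzoic (R)-3-(benzoyloxy)cyclopent-1-ene-1-carboxylic anhydride (mixed anhydride, not isolated) | O=C(OC(=O)c1ccccc1)C1=C[C@H](OC(=O)c2ccccc2)CC1 | intermediate
5 | (R)-3-(benzoyloxy)cyclopent-1-ene-1-carboxylic acid | OC(=O)C1=C[C@H](OC(=O)c2ccccc2)CC1 | intermediate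
6 | (R)-3-(chlorocarbonyl)cyclopent-2-en-1-yl benzoate (acid chloride, not isolated) | ClC(=O)C1=C[C@H](OC(=O)c2ccccc2)CC1 | intermediate
7 | (R)-3-(2-diazoacetyl)cyclopent-2-en-1-yl benzoate | [N-]=[N+]=CC(=O)C1=C[C@H](OC(=O)c2ccccc2)CC1 | intermediate
8 | (R)-3-[2-(benzoyloxy)acetyl]cyclopent-2-en-1-yl benzoate | O=C(COC(=O)c1ccccc1)C1=C[C@H](OC(=O)c2ccccc2)CC1 | intermediate
9 | (1R,2S,3R)-3-[2-(benzoyloxy)acetyl]-2,3-dihydroxycyclopentyl benzoate (both hydroxyls cis to each other, trans to the benzoate) | O[C@H]1[C@H](OC(=O)c2ccccc2)CC[C@]1(O)C(=O)COC(=O)c1ccccc1 | intermediate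
10 | (1R,2S,3R)-2-acetoxy-3-[2-(benzoyloxy)acetyl]-3-hydroxycyclopentyl benzoate | CC(=O)O[C@H]1[C@H](OC(=O)c2ccccc2)CC[C@]1(O)C(=O)COC(=O)c1ccccc1 | intermediate
11 | [(1S,2S,3R)-2-acetoxy-3-(benzoyloxy)-1-hydroxy-6-oxocyclohexyl]methyl benzoate (4,5-dihydro-2-O-acetylzeylenone) | CC(=O)O[C@H]1[C@H](OC(=O)c2ccccc2)CCC(=O)[C@]1(O)COC(=O)c1ccccc1 | intermediate
12 | 2-O-acetylzeylenone, [(1S,5R,6S)-6-acetoxy-5-(benzoyloxy)-1-hydroxy-2-oxocyclohex-3-en-1-yl]methyl benzoate | CC(=O)O[C@H]1[C@H](OC(=O)c2ccccc2)C=CC(=O)[C@]1(O)COC(=O)c1ccccc1 | target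

**Step count and risks**

Total step count: 9. Longest linear sequence: 9 (the route is linear).

Steps most likely to fail:

Step 8 (key step). What may go wrong: migration of the ring methylene C5 in place of the acetoxy-bearing C2, or partial reaction through a non-chelated conformer with loss of control at C1. The fallback changes the migrating terminus from an ester-bearing to a donor silyloxy-bearing carbon, which is an established strongly migrating group in pinacol-type shifts, and moves the acetylation behind the shift. It sets out from diol 9 (step 7 is skipped). TESOTf and 2,6-lutidine (CH2Cl2, −78 °C) should silylate only the secondary hydroxyl to give (1R,2S,3R)-3-[2-(benzoyloxy)acetyl]-3-hydroxy-2-[(triethylsilyl)oxy]cyclopentyl benzoate F1. The chelate-controlled acyloin shift, here with Me2AlCl (1.1 equiv, CH2Cl2, −40 to 0 °C), should then give [(1S,2S,3R)-3-(benzoyloxy)-1-hydroxy-6-oxo-2-[(triethylsilyl)oxy]cyclohexyl]methyl benzoate F2 with the same stereochemical course. HF·pyridine (THF, 0 °C) should free [(1S,2S,3R)-3-(benzoyloxy)-1,2-dihydroxy-6-oxocyclohexyl]methyl benzoate F3. Ac2O/pyridine at 0 °C, selective for the secondary hydroxyl, comes back to the route at 11.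

Step 9. What may go wrong: incomplete dehydrogenation or oxidative degradation of the densely oxygenated ketone under hot hypervalent-iodine conditions. The fallback is a two-stage Saegusa–Ito oxidation through an isolated silyl enol ether, setting out from 11. TMSOTf/Et3N (CH2Cl2, 0 °C) should give the only possible enol ether, with the tertiary hydroxyl silylated as well: [(1S,5R,6S)-6-acetoxy-5-(benzoyloxy)-1,2-bis[(trimethylsilyl)oxy]cyclohex-2-en-1-yl]methyl benzoate F4. Pd(OAc)2 (1.1 equiv, MeCN, rt) should convert it into [(1S,5R,6S)-6-acetoxy-5-(benzoyloxy)-2-oxo-1-[(trimethylsilyl)oxy]cyclohex-3-en-1-yl]methyl benzoate F5. Dilute aqueous HCl in THF should remove the tertiary silyl ether and come back to the route at 12.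

Step 1. What may go wrong: insufficient enantiofacial discrimination, or competing conjugate reduction or hydroboration of the doubly activated alkene. The fallback is racemic reduction followed by enzymatic resolution, setting out from 1. NaBH4/CeCl3·7H2O (MeOH, −40 °C, Luche reduction) should give racemic methyl 3-hydroxycyclopent-1-ene-1-carboxylate F6. Lipase from Burkholderia cepacia with vinyl acetate (tBuOMe, rt) should acylate the (R)-enantiomer, in line with the usual enantiopreference of lipases for secondary alcohols, to give methyl (R)-3-acetoxycyclopent-1-ene-1-carboxylate F7, which is separated from the unreacted (S)-alcohol. K2CO3 in MeOH (0 °C) should cleave the acetate and come back to the route at 2.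

**Further compounds**

F1 | step 8 | (1R,2S,3R)-3-[2-(benzoyloxy)acetyl]-3-hydroxy-2-[(triethylsilyl)oxy]cyclopentyl benzoate | CC[Si](CC)(CC)O[C@H]1[C@H](OC(=O)c2ccccc2)CC[C@]1(O)C(=O)COC(=O)c1ccccc1
F2 | step 8 | [(1S,2S,3R)-3-(benzoyloxy)-1-hydroxy-6-oxo-2-[(triethylsilyl)oxy]cyclohexyl]methyl benzoate | CC[Si](CC)(CC)O[C@H]1[C@H](OC(=O)c2ccccc2)CCC(=O)[C@]1(O)COC(=O)c1ccccc1
F3 | step 8 | [(1S,2S,3R)-3-(benzoyloxy)-1,2-dihydroxy-6-oxocyclohexyl]methyl benzoate | O[C@H]1[C@H](OC(=O)c2ccccc2)CCC(=O)[C@]1(O)COC(=O)c1ccccc1
F4 | step 9 | [(1S,5R,6S)-6-acetoxy-5-(benzoyloxy)-1,2-bis[(trimethylsilyl)oxy]cyclohex-2-en-1-yl]methyl benzoate | CC(=O)O[C@H]1[C@H](OC(=O)c2ccccc2)CC=C(O[Si](C)(C)C)[C@]1(O[Si](C)(C)C)COC(=O)c1ccccc1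
F5 | step 9 | [(1S,5R,6S)-6-acetoxy-5-(benzoyloxy)-2-oxo-1-[(trimethylsilyl)oxy]cyclohex-3-en-1-yl]methyl benzoate | CC(=O)O[C@H]1[C@H](OC(=O)c2ccccc2)C=CC(=O)[C@]1(O[Si](C)(C)C)COC(=O)c1ccccc1
F6 | step 1 | methyl 3-hydroxycyclopent-1-ene-1-carboxylate (racemic) | COC(=O)C1=CC(O)CC1
F7 | step 1 | methyl (R)-3-acetoxycyclopent-1-ene-1-carboxylate | COC(=O)C1=C[C@H](OC(C)=O)CC1
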